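**Plan**

- Retrosynthesis: the seven phenols are unmasked last from benzyl ethers, and the ring A–ring B ketone is taken back to a diarylcarbinol. Ring B (the 2,4-dihydroxy-6-methylbenzoyl ring on ring A) carries C6–CH3, C1–C(=O) and C2–O on three neighbouring carbons. The Ar–CH3 and Ar–CH(OH) bonds are therefore cut together, giving an aryne flanked by the C2 oxygen, MeMgCl and a ring A aldehyde.
- That aldehyde is cut at the ArCH2–Ar bond into 2,6-dihydroxy-4-methoxybenzaldehyde and an ortho-quinone methide of the ring A'–ring B' benzophenone. The benzophenone is cut at the ring A'–C(=O) bond into a lithiated 5-methoxyresorcinol bis-MOM ether and the ring B' aldehyde.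
- Forward: ring A comes from 2,4,6-trihydroxybenzaldehyde by 4-O-methylation, and ring A' from the aryllithium of protected 5-methoxyresorcinol added to the ring B' aldehyde. Mannich base formation, quinone methide coupling and perbenzylation give the ring A aldehyde; the three-component aryne coupling, oxidation and hydrogenolysis finish the route.
- No ring is formed; all four benzene rings are bought. The target is achiral, and the two carbinol centres made on the way (9 and 23) are racemic and are erased by oxidation.

Key step: step 13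

Assumption: 2,4,6-trihydroxybenzaldehyde (1), 2,4-dihydroxy-6-methylbenzaldehyde (3), 5-methoxyresorcinol (6), 5-fluororesorcinol (16) and methylmagnesium chloride (19) are taken as catalogue chemicals.

**Route**

Step 1
Reactants: 1 2,4,6-trihydroxybenzaldehyde
Product: 2 2,6-dihydroxy-4-methoxybenzaldehyde
Conditions: Me2SO4 (1.0 equiv), K2CO3 (1.0 equiv), acetone, 0 °C to rt
Reagents that add atoms: dimethyl sulfate, COS(=O)(=O)OC
Why: Regioselective Williamson O-methylation should take place at the 4-hydroxyl, which is para to the formyl group and not hydrogen-bonded to it, so that one equivalent of dimethyl sulfate leaves the two chelated ortho-hydroxyls free, as is known for phloroacyl compounds.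

Step 2
Reactants: 3 2,4-dihydroxy-6-methylbenzaldehyde
Product: 4 4-(benzyloxy)-2-hydroxy-6-methylbenzaldehyde
Conditions: BnBr (1.05 equiv), K2CO3 (1.1 equiv), acetone, 40 °C
Reagents that add atoms: benzyl bromide, BrCc1ccccc1
Why: Regioselective Williamson etherification should take place at the 4-hydroxyl, because the 2-hydroxyl is hydrogen-bonded to the aldehyde and its phenoxide is the less reactive one.

Step 3
Reactants: 4 4-(benzyloxy)-2-hydroxy-6-methylbenzaldehyde
Product: 5 4-(benzyloxy)-2-methoxy-6-methylbenzaldehyde
Conditions: MeI, K2CO3, DMF, 40 °C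
Reagents that add atoms: iodomethane, CI
Why: Williamson methylation of the remaining chelated phenol in a dipolar aprotic solvent fixes the one methyl ether that distinguishes ring B' from ring B.

Step 4
Reactants: 6 5-methoxyresorcinol
Product: 7 1-methoxy-3,5-bis(methoxymethoxy)benzene
Conditions: NaH (2.4 equiv), MOMCl (2.4 equiv), DMF, 0 °C to rt
Reagents that add atoms: chloromethyl methyl ether, COCCl
Why: Williamson-type O-alkylation of both phenoxides installs the two acetal groups that direct the lithiation of the next step and later come off with acid without touching the benzyl ether.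

Step 5
Reactants: 7 1-methoxy-3,5-bis(methoxymethoxy)benzene, 5 4-(benzyloxy)-2-methoxy-6-methylbenzaldehyde
Product: 9 rac-[4-(benzyloxy)-2-methoxy-6-methylphenyl][4-methoxy-2,6-bis(methoxymethoxy)phenyl]methanol, via aryllithium 8 (not isolated)
Conditions: 7 (1.15 equiv), n-BuLi (1.1 equiv), TMEDA, THF, 0 °C; 5 (1.0 equiv), −78 °C to rt; aq NH4Cl
Reagents that add atoms: none
Why: Directed ortho-metalation should remove the proton between the two methoxymethoxy groups, where both acetal oxygens hold the lithium, and 1,2-addition of the aryllithium to the aldehyde then forms the ring A'–carbinol bond; the new centre is racemic and is removed in step 6.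

Step 6
Reactants: 9 rac-[4-(benzyloxy)-2-methoxy-6-methylphenyl][4-methoxy-2,6-bis(methoxymethoxy)phenyl]methanol
Product: 10 [4-(benzyloxy)-2-methoxy-6-methylphenyl][4-methoxy-2,6-bis(methoxymethoxy)phenyl]methanone
Conditions: Dess–Martin periodinane, pyridine, CH2Cl2, 0 °C to rt
Reagents that add atoms: none
Why: Dess–Martin oxidation converts hindered, electron-rich diarylcarbinols into benzophenones under near-neutral conditions, and the pyridine buffer protects the acetals and the ionisable carbinol from acetic acid.

Step 7
Reactants: 10 [4-(benzyloxy)-2-methoxy-6-methylphenyl][4-methoxy-2,6-bis(methoxymethoxy)phenyl]methanone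
Product: 11 [4-(benzyloxy)-2-methoxy-6-methylphenyl](2,6-dihydroxy-4-methoxyphenyl)methanone
Conditions: 3 M HCl, MeOH–THF, 50 °C
Reagents that add atoms: none
Why: Acidic methanolysis of the two MOM acetals frees the two ring A' phenols, the methoxymethyl unit leaving as dimethoxymethane, while the benzyl ether and the methyl ethers are stable to dilute acid.

Step 8
Reactants: 11 [4-(benzyloxy)-2-methoxy-6-methylphenyl](2,6-dihydroxy-4-methoxyphenyl)methanone
Product: 12 [4-(benzyloxy)-2-methoxy-6-methylphenyl]{3-[(dimethylamino)methyl]-2,6-dihydroxy-4-methoxyphenyl}methanone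
Conditions: N,N,N',N'-tetramethylmethanediamine (1.0 equiv), 1,4-dioxane, 40 °C
Reagents that add atoms: N,N,N',N'-tetramethylmethanediamine, CN(C)CN(C)C
Why: The phenolic Mannich reaction should aminomethylate one of the two equivalent free positions of ring A' (ortho to a hydroxyl), the single equivalent of aminal limiting double substitution, while the fully etherified ring B' stays inert.

Step 9
Reactants: 12 [4-(benzyloxy)-2-methoxy-6-methylphenyl]{3-[(dimethylamino)methyl]-2,6-dihydroxy-4-methoxyphenyl}methanone, 2 2,6-dihydroxy-4-methoxybenzaldehyde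
Product: 14 3-{[3-(4-(benzyloxy)-2-methoxy-6-methylbenzoyl)-2,4-dihydroxy-6-methoxyphenyl]methyl}-2,6-dihydroxy-4-methoxybenzaldehyde, via ortho-quinone methide 13 (not isolated)
Conditions: 2 (4 equiv), 1,4-dioxane, 100 °C, N2 sweep
Reagents that add atoms: none
Why: Thermal loss of dimethylamine from the ortho-hydroxybenzylamine gives the ortho-quinone methide, which is intercepted in a Michael-type Friedel–Crafts C-alkylation by the free resorcinol position of 2, used in excess to outrun self-condensation; this is the established way to unsymmetrical methylene-bridged acylphloroglucinols.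

Step 10
Reactants: 14 3-{[3-(4-(benzyloxy)-2-methoxy-6-methylbenzoyl)-2,4-dihydroxy-6-methoxyphenyl]methyl}-2,6-dihydroxy-4-methoxybenzaldehyde
Product: 15 2,6-bis(benzyloxy)-3-{[2,4-bis(benzyloxy)-3-(4-(benzyloxy)-2-methoxy-6-methylbenzoyl)-6-methoxyphenyl]methyl}-4-methoxybenzaldehyde
Conditions: BnBr (6 equiv), K2CO3 (6 equiv), n-Bu4NI (cat.), DMF, 50 °C
Reagents that add atoms: benzyl bromide, BrCc1ccccc1
Why: Fourfold Williamson benzylation with excess halide and iodide catalysis should cap all four chelated phenols, removing every acidic proton before the Grignard step and making the methylene bridge stable to base.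

Step 11
Reactants: 16 5-fluororesorcinol
Product: 17 1,3-bis(benzyloxy)-5-fluorobenzene
Conditions: BnBr (2.2 equiv), K2CO3, DMF, 60 °C
Reagents that add atoms: benzyl bromide, BrCc1ccccc1
Why: Plain Williamson etherification of both phenols gives the ring B oxygens in the form that is cleaved together with all other benzyl ethers at the end.

Step 12
Reactants: 17 1,3-bis(benzyloxy)-5-fluorobenzene
Product: 18 1,5-bis(benzyloxy)-2-bromo-3-fluorobenzene
Conditions: NBS (1.0 equiv), MeCN, 0 °C to rt
Reagents that add atoms: N-bromosuccinimide, O=C1CCC(=O)N1Br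
Why: Electrophilic aromatic bromination should go to the carbon next to fluorine, which is para to one benzyloxy group and ortho to the other and less crowded than the carbon between the two benzyloxy groups, as seen with 3,5-dialkoxytoluenes and 3,5-dialkoxyhalobenzenes.

Step 13
Reactants: 18 1,5-bis(benzyloxy)-2-bromo-3-fluorobenzene, 19 methylmagnesium chloride, 15 2,6-bis(benzyloxy)-3-{[2,4-bis(benzyloxy)-3-(4-(benzyloxy)-2-methoxy-6-methylbenzoyl)-6-methoxyphenyl]methyl}-4-methoxybenzaldehyde
Product: 23 rac-[2,6-bis(benzyloxy)-3-({2,4-bis(benzyloxy)-3-[(2,4-bis(benzyloxy)-6-methylphenyl)(hydroxy)methyl]-6-methoxyphenyl}methyl)-4-methoxyphenyl][4-(benzyloxy)-2-methoxy-6-methylphenyl]methanone, via fluoroarylmagnesium chloride 20 (not isolated), via 3,5-bis(benzyloxy)benzyne 21 (not isolated), via methylated arylmagnesium chloride 22 (not isolated)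
Conditions: 18 (2.5 equiv), i-PrMgCl·LiCl (2.5 equiv), THF, −10 °C; 19 (2.4 equiv), −10 to 45 °C; 15 (1.0 equiv) in THF, 0 °C to rt; aq NH4Cl
Reagents that add atoms: methylmagnesium chloride, C[Mg]Cl
Why: Bromine–magnesium exchange at the carbon between fluorine and benzyloxy gives 20, which loses MgFCl on warming to aryne 21; MeMgCl adds to the aryne carbon remote from the flanking benzyloxy group, leaving magnesium on the carbon beside that oxygen (22), and this arylmagnesium then adds to the aldehyde of 15 (aryne carbomagnesiation followed by Grignard 1,2-addition). The closest known reaction type is the three-component coupling of 3-alkoxyarynes from ortho-halofluoroarenes with a Grignard reagent and an electrophile, as used for resorcylates. No ring is closed; the Ar–CH3 and Ar–CH(OH) bonds form on adjacent carbons of ring B in one flask. The carbinol carbon is the only new stereocentre, nothing controls it, it forms as a racemate and is erased in step 14. Regioselectivity rests on the inductive pull of the benzyloxy oxygen next to the triple bond, which stabilises the developing aryl anion at the proximal carbon, and chemoselectivity rests on the aldehyde being far more electrophilic than the tetra-ortho-substituted diaryl ketone of the ring A'–ring B' half. MeMgCl is kept just below one equivalent per 18 and 18 is used in excess over 15, so that little free MeMgCl should remain to attack the aldehyde when 15 is added.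

Step 14
Reactants: 23 rac-[2,6-bis(benzyloxy)-3-({2,4-bis(benzyloxy)-3-[(2,4-bis(benzyloxy)-6-methylphenyl)(hydroxy)methyl]-6-methoxyphenyl}methyl)-4-methoxyphenyl][4-(benzyloxy)-2-methoxy-6-methylphenyl]methanone
Product: 24 [2,6-bis(benzyloxy)-3-({2,4-bis(benzyloxy)-3-[2,4-bis(benzyloxy)-6-methylbenzoyl]-6-methoxyphenyl}methyl)-4-methoxyphenyl][4-(benzyloxy)-2-methoxy-6-methylphenyl]methanone
Conditions: Dess–Martin periodinane, pyridine, CH2Cl2, rt
Reagents that add atoms: none
Why: Dess–Martin oxidation of the hindered diarylcarbinol gives the second benzophenone and removes the racemic centre, the buffer preventing acid ionisation of the electron-rich carbinol.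

Step 15
Reactants: 24 [2,6-bis(benzyloxy)-3-({2,4-bis(benzyloxy)-3-[2,4-bis(benzyloxy)-6-methylbenzoyl]-6-methoxyphenyl}methyl)-4-methoxyphenyl][4-(benzyloxy)-2-methoxy-6-methylphenyl]methanone
Product: 25 (2,6-dihydroxy-3-{[2,4-dihydroxy-3-(2,4-dihydroxy-6-methylbenzoyl)-6-methoxyphenyl]methyl}-4-methoxyphenyl)(4-hydroxy-2-methoxy-6-methylphenyl)methanone (CNP0596095.0)
Conditions: H2 (1 atm), 10% Pd/C, EtOAc–MeOH, rt
Reagents that add atoms: none
Why: Catalytic hydrogenolysis cleaves all seven benzyl aryl ethers, while the three methyl ethers, the diarylmethane and the hindered, hydrogen-bonded benzophenone carbonyls should survive at ambient pressure with monitoring.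

**Compound list**

1 | 2,4,6-trihydroxybenzaldehyde | O=Cc1c(O)cc(O)cc1O | starting material
2 | 2,6-dihydroxy-4-methoxybenzaldehyde | COc1cc(O)c(C=O)c(O)c1 | intermediate
3 | 2,4-dihydroxy-6-methylbenzaldehyde | Cc1cc(O)cc(O)c1C=O | starting material
4 | 4-(benzyloxy)-2-hydroxy-6-methylbenzaldehyde | Cc1cc(OCc2ccccc2)cc(O)c1C=O | intermediate
5 | 4-(benzyloxy)-2-methoxy-6-methylbenzaldehyde | COc1cc(OCc2ccccc2)cc(C)c1C=O | intermediate
6 | 5-methoxyresorcinol (5-methoxybenzene-1,3-diol) | COc1cc(O)cc(O)c1 | starting material
7 | 1-methoxy-3,5-bis(methoxymethoxy)benzene | COCOc1cc(OC)cc(OCOC)c1 | intermediate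
8 | [4-methoxy-2,6-bis(methoxymethoxy)phenyl]lithium | [Li]c1c(OCOC)cc(OC)cc1OCOC | intermediate
9 | rac-[4-(benzyloxy)-2-methoxy-6-methylphenyl][4-methoxy-2,6-bis(methoxymethoxy)phenyl]methanol | COCOc1cc(OC)cc(OCOC)c1C(O)c1c(C)cc(OCc2ccccc2)cc1OC | intermediate
10 | [4-(benzyloxy)-2-methoxy-6-methylphenyl][4-methoxy-2,6-bis(methoxymethoxy)phenyl]methanone | COCOc1cc(OC)cc(OCOC)c1C(=O)c1c(C)cc(OCc2ccccc2)cc1OC | intermediate
11 | [4-(benzyloxy)-2-methoxy-6-methylphenyl](2,6-dihydroxy-4-methoxyphenyl)methanone | COc1cc(O)c(C(=O)c2c(C)cc(OCc3ccccc3)cc2OC)c(O)c1 | intermediate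
12 | [4-(benzyloxy)-2-methoxy-6-methylphenyl]{3-[(dimethylamino)methyl]-2,6-dihydroxy-4-methoxyphenyl}methanone | COc1cc(O)c(C(=O)c2c(C)cc(OCc3ccccc3)cc2OC)c(O)c1CN(C)C | intermediate
13 | 2-[4-(benzyloxy)-2-methoxy-6-methylbenzoyl]-3-hydroxy-5-methoxy-6-methylidenecyclohexa-2,4-dien-1-one (ortho-quinone methide) | C=C1C(OC)=CC(O)=C(C(=O)c2c(C)cc(OCc3ccccc3)cc2OC)C1=O | intermediate
14 | 3-{[3-(4-(benzyloxy)-2-methoxy-6-methylbenzoyl)-2,4-dihydroxy-6-methoxyphenyl]methyl}-2,6-dihydroxy-4-methoxybenzaldehyde | COc1cc(O)c(C=O)c(O)c1Cc1c(OC)cc(O)c(C(=O)c2c(C)cc(OCc3ccccc3)cc2OC)c1O | intermediate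
15 | 2,6-bis(benzyloxy)-3-{[2,4-bis(benzyloxy)-3-(4-(benzyloxy)-2-methoxy-6-methylbenzoyl)-6-methoxyphenyl]methyl}-4-methoxybenzaldehyde | COc1cc(OCc2ccccc2)c(C=O)c(OCc2ccccc2)c1Cc1c(OC)cc(OCc2ccccc2)c(C(=O)c2c(C)cc(OCc3ccccc3)cc2OC)c1OCc1ccccc1 | intermediate
16 | 5-fluororesorcinol (5-fluorobenzene-1,3-diol) | Oc1cc(O)cc(F)c1 | starting material
17 | 1,3-bis(benzyloxy)-5-fluorobenzene | Fc1cc(OCc2ccccc2)cc(OCc2ccccc2)c1 | intermediate
18 | 1,5-bis(benzyloxy)-2-bromo-3-fluorobenzene | Fc1cc(OCc2ccccc2)cc(OCc2ccccc2)c1Br | intermediate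
19 | methylmagnesium chloride | C[Mg]Cl | starting material
20 | [2,4-bis(benzyloxy)-6-fluorophenyl]magnesium chloride | Fc1cc(OCc2ccccc2)cc(OCc2ccccc2)c1[Mg]Cl | intermediate
21 | 3,5-bis(benzyloxy)benzyne (1,2-didehydro-3,5-bis(benzyloxy)benzene) | C1#CC(OCc2ccccc2)=CC(OCc2ccccc2)=C1 | intermediate
22 | [2,4-bis(benzyloxy)-6-methylphenyl]magnesium chloride | Cc1cc(OCc2ccccc2)cc(OCc2ccccc2)c1[Mg]Cl | intermediate
23 | rac-[2,6-bis(benzyloxy)-3-({2,4-bis(benzyloxy)-3-[(2,4-bis(benzyloxy)-6-methylphenyl)(hydroxy)methyl]-6-methoxyphenyl}methyl)-4-methoxyphenyl][4-(benzyloxy)-2-methoxy-6-methylphenyl]methanone | COc1cc(OCc2ccccc2)c(C(O)c2c(C)cc(OCc3ccccc3)cc2OCc2ccccc2)c(OCc2ccccc2)c1Cc1c(OC)cc(OCc2ccccc2)c(C(=O)c2c(C)cc(OCc3ccccc3)cc2OC)c1OCc1ccccc1 | intermediate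
24 | [2,6-bis(benzyloxy)-3-({2,4-bis(benzyloxy)-3-[2,4-bis(benzyloxy)-6-methylbenzoyl]-6-methoxyphenyl}methyl)-4-methoxyphenyl][4-(benzyloxy)-2-methoxy-6-methylphenyl]methanone | COc1cc(OCc2ccccc2)c(C(=O)c2c(C)cc(OCc3ccccc3)cc2OCc2ccccc2)c(OCc2ccccc2)c1Cc1c(OC)cc(OCc2ccccc2)c(C(=O)c2c(C)cc(OCc3ccccc3)cc2OC)c1OCc1ccccc1 | intermediate
25 | (2,6-dihydroxy-3-{[2,4-dihydroxy-3-(2,4-dihydroxy-6-methylbenzoyl)-6-methoxyphenyl]methyl}-4-methoxyphenyl)(4-hydroxy-2-methoxy-6-methylphenyl)methanone (CNP0596095.0) | COc1cc(O)c(C(=O)c2c(C)cc(O)cc2O)c(O)c1Cc1c(OC)cc(O)c(C(=O)c2c(C)cc(O)cc2OC)c1O | target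

**Count and risks**

Total steps: 15. Longest linear sequence: 11 steps (3 to 25 through steps 2, 3, 5, 6, 7, 8, 9, 10, 13, 14 and 15).

Step 13. What may go wrong: residual MeMgCl or i-PrMgCl may consume the aldehyde before the doubly ortho-substituted arylmagnesium 22 adds, the addition of 22 to the hindered aldehyde may stall, or the aryne may oligomerise with 22. The fallback sets out from aldehyde 15 and comes back at carbinol 23, with the methyl group already in place on the nucleophile. Commercial orcinol would be dibenzylated (BnBr, K2CO3, DMF) to 1,3-bis(benzyloxy)-5-methylbenzene F1. NBS in MeCN would brominate it between the methyl and a benzyloxy group to give 1,5-bis(benzyloxy)-2-bromo-3-methylbenzene F2. Bromine–lithium exchange with n-BuLi in THF at −78 °C would give [2,4-bis(benzyloxy)-6-methylphenyl]lithium F3, which should add to 15 at −78 to 0 °C and give 23 after an NH4Cl quench.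

Step 9. What may go wrong: the quinone methide 13 may be captured by unreacted 12 or by product 14 rather than by 2, giving oligomers, or 2 may be alkylated twice. The fallback sets out from benzophenone 11 and aldehyde 2 and comes back at 14 without any preformed electrophile. The two phenols would be cross-condensed with aqueous formaldehyde (about 3 equiv) and catalytic KOH in EtOH at rt, with 2 in fivefold excess. The statistical hydroxymethylation–condensation known for acylphloroglucinols should then turn most of 11 into 14, and the symmetric bis-aldehyde from 2 would be removed by chromatography. This fallback makes no compound outside the list (F0).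

Step 10. What may go wrong: the polyphenoxide may undergo base-induced scission or scrambling of the methylene bridge, and the two hydroxyls flanked by a carbonyl and the bridge may be benzylated incompletely. The fallback sets out from 14 and comes back at 15 without ever forming a free phenoxide. It is a fourfold Mitsunobu etherification with benzyl alcohol (PPh3, diisopropyl azodicarboxylate, THF, 0 °C to rt), in which each neutral phenol attacks the benzyloxyphosphonium ion. This fallback makes no compound outside the list (F0).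

**Further compounds**

F1 | step 13 | 1,3-bis(benzyloxy)-5-methylbenzene | Cc1cc(OCc2ccccc2)cc(OCc2ccccc2)c1
F2 | step 13 | 1,5-bis(benzyloxy)-2-bromo-3-methylbenzene | Cc1cc(OCc2ccccc2)cc(OCc2ccccc2)c1Br
F3 | step 13 | [2,4-bis(benzyloxy)-6-methylphenyl]lithium | [Li]c1c(C)cc(OCc2ccccc2)cc1OCc1ccccc1
F0 | step 9 | none | none
F0 | step 10 | none | none
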